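**Retrosynthetic overview**

1. Target 13 ⇒ 12 (the C3 carboxamide is the masked CH2NMe2 group) ⇒ 11 (C2–Br comes from C2–OH).
2. 11 ⇒ 10 by cutting C2–C3 of the pyrrole ring. The plan rests on C2 of the pyrrole ring, which bears only bromine and no carbon substituent. It can therefore enter as the carbonyl carbon of a methyl carbamate on N1 (carbonic acid level), which the C3 amide enolate attacks.
3. 10 ⇒ 1 + 2 + 6 + 9: amide coupling, nitro reduction, carbamoylation, bromination para to nitrogen (the later C5–Br; the later C6–Br is already in 1), then N-methylation. This replaces a nitroarene C–H substitution, whose regiochemistry next to a ring bromine is uncertain, with steps of fixed regiochemistry.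
4. Ring order: the benzene ring comes from 1; the pyrrole ring is the only ring formed, in step 6.

Key step: step 6

Remark: 11 is drawn as its 2-hydroxyindole tautomer; the 3H-oxindole tautomer is the same compound for the purposes of steps 6 and 7.

**Route**

Step 1
Reactants: 1 2-(4-bromo-2-nitrophenyl)acetic acid; 2 dimethylamine
Product: 4 2-(4-bromo-2-nitrophenyl)-N,N-dimethylacetamide, via acyl imidazolide 3 (not isolated)
Conditions: CDI (1.1 equiv), THF, rt; then Me2NH (2 M in THF), rt
Reagents that add atoms: dimethylamine, CNC
Why: Amide coupling through the N-acylimidazole, which dimethylamine should acylate cleanly while the nitro group and the aryl bromide stay inert.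

Step 2
Reactants: 4 2-(4-bromo-2-nitrophenyl)-N,N-dimethylacetamide
Product: 5 2-(2-amino-4-bromophenyl)-N,N-dimethylacetamide
Conditions: Fe powder, NH4Cl, EtOH/H2O (4:1), 65 °C; filtered and used crude
Reagents that add atoms: none
Why: Béchamp-type nitro reduction under nearly neutral conditions should spare the aryl bromide, and the tertiary amide should resist lactamisation by the aniline at this pH and temperature.

Step 3
Reactants: 5 2-(2-amino-4-bromophenyl)-N,N-dimethylacetamide; 6 methyl chloroformate
Product: 7 methyl N-[5-bromo-2-[2-(dimethylamino)-2-oxoethyl]phenyl]carbamate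
Conditions: ClCO2Me, pyridine, CH2Cl2, 0 °C to rt
Reagents that add atoms: methyl chloroformate, COC(=O)Cl
Why: Schotten–Baumann-type N-acylation of the aniline with a chloroformate installs the future C2 carbon, removes the lactamisation risk and tempers the ring for a single bromination.

Step 4
Reactants: 7 methyl N-[5-bromo-2-[2-(dimethylamino)-2-oxoethyl]phenyl]carbamate
Product: 8 methyl N-[4,5-dibromo-2-[2-(dimethylamino)-2-oxoethyl]phenyl]carbamate
Conditions: NBS (1.05 equiv), DMF, rt to 40 °C, dark
Reagents that add atoms: N-bromosuccinimide, O=C1CCC(=O)N1Br
Why: Electrophilic aromatic bromination directed by the carbamate nitrogen should go to its open para position (C4, also ortho to the existing bromine), because the competing ortho position C6 is wedged between the carbamate and bromine.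

Step 5
Reactants: 8 methyl N-[4,5-dibromo-2-[2-(dimethylamino)-2-oxoethyl]phenyl]carbamate; 9 iodomethane
Product: 10 methyl N-[4,5-dibromo-2-[2-(dimethylamino)-2-oxoethyl]phenyl]-N-methylcarbamate
Conditions: NaH (1.0 equiv), DMF, 0 °C; then MeI, 0 °C to rt
Reagents that add atoms: iodomethane, CI
Why: N-alkylation of the carbamate anion; the N–H is several pKa units more acidic than the benzylic CH2, so one equivalent of NaH should deprotonate nitrogen only, and holding the base to one equivalent avoids early ring closure and C-methylation.

Step 6
Reactants: 10 methyl N-[4,5-dibromo-2-[2-(dimethylamino)-2-oxoethyl]phenyl]-N-methylcarbamate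
Product: 11 5,6-dibromo-2-hydroxy-N,N,1-trimethylindole-3-carboxamide
Conditions: KOtBu (2.2 equiv), THF, 0 °C to rt, N2; then aq. HCl
Reagents that add atoms: none
Why: KOtBu removes a proton from the only acidic CH2 (benzylic and alpha to the dimethylamide), and the amide enolate adds to the carbamate carbonyl on N1; loss of methoxide from the tetrahedral intermediate forms C2–C3. The closest known reaction types are the Dieckmann condensation and the base-mediated (activated Madelung-type) closures of ortho-acylamino arylacetic acid derivatives, here with a carbamate as the acyl partner. The five-membered pyrrole ring closes in the 5-(enolexo)-exo-trig mode and no stereocentre is formed. The step needs C-acylation at this one carbonyl only, which the substrate secures: there is one enolisable CH2, one carbonyl within five-ring reach, and the N-methyl group rules out N–H deprotonation (which would deactivate the carbamate) and N-lactamisation onto the side-chain amide. Should the tetrahedral intermediate expel the anilide nitrogen in place of methoxide, the N-anion would reclose on the new methyl ester to the same product. The acidic beta-dicarbonyl product is deprotonated by the second equivalent of base, which drives the closure, and alkoxide at this temperature leaves the aryl bromides alone.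

Step 7
Reactants: 11 5,6-dibromo-2-hydroxy-N,N,1-trimethylindole-3-carboxamide
Product: 12 2,5,6-tribromo-N,N,1-trimethylindole-3-carboxamide
Conditions: POBr3 (3 equiv), 1,2-dichloroethane, 85 °C; then ice-water
Reagents that add atoms: phosphorus oxybromide, O=P(Br)(Br)Br
Why: Deoxybromination of the enolised lactam: O-phosphorylation at C2 and addition–elimination by bromide, driven by aromatisation to the indole, as in the known conversion of 3-acyloxindoles into 2-haloindoles with phosphorus oxyhalides; any Vilsmeier-type activation of the carboxamide is undone by the aqueous quench.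

Step 8
Reactants: 12 2,5,6-tribromo-N,N,1-trimethylindole-3-carboxamide
Product: 13 2,5,6-tribromo-1-methylgramine
Conditions: AlH3 (from LiAlH4 and AlCl3, 3:1), THF, 0 °C; then Na2SO4·10H2O
Reagents that add atoms: none
Why: Alane reduction of a tertiary amide to the amine via the O-aluminated hemiaminal and the iminium ion; the electrophilic hydride should add 1,2 at the carbonyl at 0 °C and leave the three C–Br bonds intact.

**Compound list**

1 | 2-(4-bromo-2-nitrophenyl)acetic acid | O=C(O)Cc1ccc(Br)cc1[N+](=O)[O-] | starting material
2 | dimethylamine | CNC | starting material
3 | 2-(4-bromo-2-nitrophenyl)-1-(imidazol-1-yl)ethan-1-one (acyl imidazolide, not isolated) | O=C(Cc1ccc(Br)cc1[N+](=O)[O-])n1ccnc1 | intermediate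
4 | 2-(4-bromo-2-nitrophenyl)-N,N-dimethylacetamide | CN(C)C(=O)Cc1ccc(Br)cc1[N+](=O)[O-] | intermediate
5 | 2-(2-amino-4-bromophenyl)-N,N-dimethylacetamide | CN(C)C(=O)Cc1ccc(Br)cc1N | intermediate
6 | methyl chloroformate | COC(=O)Cl | starting material
7 | methyl N-[5-bromo-2-[2-(dimethylamino)-2-oxoethyl]phenyl]carbamate | COC(=O)Nc1cc(Br)ccc1CC(=O)N(C)C | intermediate
8 | methyl N-[4,5-dibromo-2-[2-(dimethylamino)-2-oxoethyl]phenyl]carbamate | COC(=O)Nc1cc(Br)c(Br)cc1CC(=O)N(C)C | intermediate
9 | iodomethane | CI | starting material
10 | methyl N-[4,5-dibromo-2-[2-(dimethylamino)-2-oxoethyl]phenyl]-N-methylcarbamate | COC(=O)N(C)c1cc(Br)c(Br)cc1CC(=O)N(C)C | intermediate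
11 | 5,6-dibromo-2-hydroxy-N,N,1-trimethylindole-3-carboxamide | CN(C)C(=O)c1c(O)n(C)c2cc(Br)c(Br)cc12 | intermediate
12 | 2,5,6-tribromo-N,N,1-trimethylindole-3-carboxamide | CN(C)C(=O)c1c(Br)n(C)c2cc(Br)c(Br)cc12 | intermediate
13 | 2,5,6-tribromo-1-methylgramine | CN(C)Cc1c(Br)n(C)c2cc(Br)c(Br)cc12 | target

**Step count**

Total steps: 8. Longest linear sequence: 8 steps (from 1).

**Steps most likely to fail**

Step 6. The enolate may form too slowly relative to alkoxide attack on the carbamate, which would cleave it to the N-methylaniline, or the tetrahedral adduct may revert so that closure stalls. The fallback gives up the carbanion acylation, closes the pyrrole ring at N1–C2 by lactamisation, and brings in C2–Br and the C3 carbon together. Setting out from 10, heating in 48% aq. HBr/AcOH should cleave the methyl carbamate (bromide attack at the O-methyl group, then decarboxylation). The freed N-methylaniline should then lactamise onto the side-chain amide to give 5,6-dibromo-1-methylindolin-2-one F1. Vilsmeier–Haack bromoformylation (POBr3, DMF, CHCl3, reflux, aqueous work-up) should convert this into 2,5,6-tribromo-1-methylindole-3-carbaldehyde F2. Reductive amination (Me2NH, NaBH(OAc)3, AcOH, 1,2-dichloroethane, rt) then comes back to the route at 13.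

Step 7. POBr3 may be consumed by activation of the exocyclic tertiary amide oxygen, so that the C2 oxygen is exchanged incompletely or the material decomposes at the temperature required. The fallback separates activation from displacement. Setting out from 11, triflation of the enolate under basic conditions (NaH, PhNTf2, THF, 0 °C to rt) should occur at the C2 oxygen, since that restores the aromatic indole, and give 5,6-dibromo-3-(dimethylcarbamoyl)-1-methylindol-2-yl trifluoromethanesulfonate F3. Displacement of the triflate by bromide (LiBr, MeCN, 80 °C), an addition–elimination at C2 activated by the C3 carbonyl, comes back to the route at 12.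

Step 8. Hydride may remove the C2 bromine by addition–elimination, or the aluminium Lewis acid may ionise the new C–N bond of the gramine and cause over-reduction to the 3-methylindole. The fallback activates the amide electrophilically and reduces with a mild borohydride. Setting out from 12, Tf2O (CH2Cl2, 0 °C) should give [(2,5,6-tribromo-1-methylindol-3-yl)(trifluoromethylsulfonyloxy)methylidene]dimethylammonium trifluoromethanesulfonate F4, which is not isolated. NaBH4 (THF, rt) should reduce it through the iminium ion and come back to the route at 13.

Further compounds
F1 | step 6 | 5,6-dibromo-1-methylindolin-2-one | CN1C(=O)Cc2cc(Br)c(Br)cc21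
F2 | step 6 | 2,5,6-tribromo-1-methylindole-3-carbaldehyde | Cn1c(Br)c(C=O)c2cc(Br)c(Br)cc21
F3 | step 7 | 5,6-dibromo-3-(dimethylcarbamoyl)-1-methylindol-2-yl trifluoromethanesulfonate | CN(C)C(=O)c1c(OS(=O)(=O)C(F)(F)F)n(C)c2cc(Br)c(Br)cc12
F4 | step 8 | [(2,5,6-tribromo-1-methylindol-3-yl)(trifluoromethylsulfonyloxy)methylidene]dimethylammonium trifluoromethanesulfonate | C[N+](C)=C(OS(=O)(=O)C(F)(F)F)c1c(Br)n(C)c2cc(Br)c(Br)cc12.[O-]S(=O)(=O)C(F)(F)F
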